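## The problem

The target is a flavonol in which benzene ring A is fused to 4-pyranone ring C, and ring C carries catechol ring B at C2, a hydroxyl at C3 and the carbonyl at C4. It has no stereocentre, so the whole task is to place seven oxygen atoms and to tell five free hydroxyls from two methyl ethers. Ring A is fully substituted, with hydroxyls at C5 and C7 alternating with methoxyls at C6 and C8, a pattern that selective methylation of a polyphenol cannot deliver and that is best fixed on a simple benzene before ring C exists. The free compound combines a catechol, a pentaoxygenated benzene and an enolic 3-hydroxy-4-pyranone, so it is oxidised easily once deprotonated in air and its pyranone is opened by hot alkoxide. The polyphenol should therefore be released only in the last step, under neutral conditions, from ethers that cleave without touching the O–CH3 bonds. The C3 hydroxyl sits on the C2=C3 enol-ether bond and can be added late by oxidation of a flavone. The key step rests on two features: C4 is a lone carbonyl carbon between C4a and C3 and can come from carbon monoxide, and ring A without C4 has a mirror plane through C4a and C7 that exchanges the oxygen on C5 with that on C8a and the methoxyl on C6 with that on C8, so a leaving group at C4a is flanked by two equivalent oxygen functions and closure through either gives the same flavone.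

## Retrosynthesis

**Target 15 to flavonol 14.** The four O–benzyl bonds at O5, O7, O3' and O4' are cut. Hydrogenolysis is neutral and non-oxidising and leaves the two methyl ethers alone, which no Lewis-acid dealkylation would do reliably. The forward step must only spare the tetrasubstituted C2=C3 bond of 14.

**Flavonol 14 to flavone 12.** The C3–O bond is cut. Flavone 12 is the direct outcome of an alkyne annulation, and epoxidation of its C2=C3 bond to epoxide 13 followed by acid-catalysed opening is the established way from a flavone to a flavonol. All phenols must be capped in the forward reaction, and ring A of 12 has no C–H left to oxidise.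

**Flavone 12 to flavone 11.** The two O–benzyl bonds at O5 and O7 are cut. The annulation releases both phenols of ring A, so they are re-protected with the group already present on ring B, and one hydrogenolysis clears all four at the end.

**Flavone 11 to iodide 5, alkyne 8 and carbon monoxide.** Three bonds of ring C are cut: C4a–C4, C4–C3 and O1–C2. The cut removes the whole pyranone in one operation and leaves two pieces of similar size: a symmetric pentaoxygenated iodobenzene and a terminal aryl alkyne. A Baker–Venkataraman or chalcone route would first need an acyl group on the crowded ring A and then a selective single O-acylation or a protected aldol; here the mirror symmetry of 5 removes every regiochemical question. The forward reaction must favour carbonylative over direct coupling and six-membered over five-membered closure; it passes through ynone 9 and enaminone 10.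

**Alkyne 8 to aldehyde 6 and diazophosphonate 7.** The C≡C bond is formed by one-carbon homologation of a commercial aldehyde that already carries the benzyl ethers. This is shorter than a Sonogashira route from an aryl halide with a silyl alkyne.

**Iodide 5 to triol 3 via iodotriol 4.** Three O–acetyl bonds and then the C–I bond are cut. Triol 3 has a single ring C–H, ortho to two hydroxyls and para to the third, so iodination can only occur where it is wanted. The acetates make the iodide storable and mask the ortho oxygens until the palladium steps are over.

**Triol 3 to tribromide 2 to resorcinol 1.** Three C–O bonds are cut back to C–Br, then two O–methyl bonds. In 1 the bromines already mark the three future hydroxyl carbons and the two hydroxyls mark the future methoxyls. Methylation followed by threefold hydroxylation therefore sets the alternating pattern without any selective step.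

## Roads not taken

Alternative 1: Late twofold methoxylation of the quercetin nucleus.
- **Cut:** the two C–OMe bonds at C6 and C8 of an intact flavonol.
- **Forward:** commercial quercetin A1 would be benzylated at every hydroxyl except the chelated one at C5 and brominated at C6 and C8. This would give 3,7-bis(benzyloxy)-2-[3,4-bis(benzyloxy)phenyl]-6,8-dibromo-5-hydroxy-4H-chromen-4-one A2. In the key step NaOMe and CuBr (monovalent copper) in DMF and methanol would replace both bromides of A2 by methoxyl. The product would be 3,7-bis(benzyloxy)-2-[3,4-bis(benzyloxy)phenyl]-5-hydroxy-6,8-dimethoxy-4H-chromen-4-one A3, and hydrogenolysis of A3 would give target 15.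
- **Merits:** the carbon skeleton and the C3 oxygen are bought with A1; about four steps; no carbon monoxide and no late oxidation.
- **Weak points:** both bromides of A2 are flanked on two sides and must be substituted in hot methoxide on a chromone that alkoxide can open at C2. Any hydrodebromination gives 6- or 8-monomethoxy congeners that will be hard to separate from A3.
- **Comparison:** this road is clearly shorter, by about five steps, and is the better one if the double substitution on A2 is clean. The chosen plan sets against it that all ring A oxygens are placed on a cheap benzene before the skeleton exists, that no chromone meets hot alkoxide, and that ring B can be varied through alkyne 8.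

Alternative 2: Biomimetic Claisen cyclisation that builds ring A.
- **Cut:** the C4a–C5 bond, so that ring A comes from an open chain.
- **Forward:** methyl (E)-9-[3,4-bis(benzyloxy)phenyl]-2,4-dimethoxy-3,5,7-trioxonon-8-enoate A4 would cyclise under Mg(OMe)2 by attack of chain carbon 6 on the ester carbonyl. The product would be the chalcone (E)-3-[3,4-bis(benzyloxy)phenyl]-1-(2,4,6-trihydroxy-3,5-dimethoxyphenyl)prop-2-en-1-one A5. Algar–Flynn–Oyamada oxidation of A5 and hydrogenolysis would then lead to target 15.
- **Merits:** the oxygen pattern is written into the chain of A4, no ring A protecting groups are needed, and the oxidative cyclisation of A5 could form O1–C2 and the C3 hydroxyl together.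
- **Weak points:** A4 holds two α-methoxy-β-dicarbonyl units and an enone, and making it would take more steps than the whole chosen route. Aldol and lactonisation modes compete with the Claisen closure. Chalcones with a second ortho hydroxyl, such as A5, tend to give aurones under Algar–Flynn–Oyamada conditions.
- **Comparison:** the chosen plan buys ring A as an aromatic compound and forms only ring C. Alternative 2 is better only in avoiding palladium and protecting groups on ring A.

Alternative 3: Copper-closed O1–C8a bond on a dibromo diketone.
- **Cut:** the O1–C8a bond.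
- **Forward:** the enolate oxygen of 1-[4-(benzyloxy)-2,6-dibromo-3,5-dimethoxyphenyl]-2-(benzyloxy)-3-[3,4-bis(benzyloxy)phenyl]propane-1,3-dione A6 would displace one ortho bromide under CuI (monovalent copper), 1,10-phenanthroline and K3PO4. The product would be 3,7-bis(benzyloxy)-2-[3,4-bis(benzyloxy)phenyl]-5-bromo-6,8-dimethoxy-4H-chromen-4-one A7.
- **Merits:** the C3 oxygen is carried from the start in A6, so no late oxidation is needed; the two bromides of A6 are equivalent, so there is no regiochemical issue.
- **Weak points:** A6 needs a Claisen-type acylation at a carbonyl flanked by two bromines. Its trisubstituted enolate may arylate at carbon or fail to close. The bromide left at C5 in A7 must be turned into a hydroxyl in a second C–O coupling before hydrogenolysis, or it is lost as C–H.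
- **Comparison:** the road through A7 is better in avoiding the dioxirane step and carbon monoxide. The chosen plan also needs a C–O coupling (the threefold hydroxylation of 2), but on a cheap early intermediate and not on the assembled flavonol.

Key step: step 6

Remark on the chemistry: the target is achiral; the only stereocentres on the route are the two of the transient epoxide 13, which forms as a racemate and is consumed in the same step. Compounds 1, 6 and 7 are taken as purchased.

## Route

Step 1
Reactants: 1 2,4,6-tribromobenzene-1,3-diol (2,4,6-tribromoresorcinol)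
Product: 2 1,3,5-tribromo-2,4-dimethoxybenzene
Conditions: MeI, K2CO3, DMF, rt to 40 °C
Reagents that add atoms: iodomethane, CI
Why: Williamson O-methylation; both hydroxyls are acidic because each lies between two bromines, the small electrophile tolerates the crowding, and every ring position ortho or para to oxygen is blocked, so C-alkylation cannot compete.

Step 2
Reactants: 2 1,3,5-tribromo-2,4-dimethoxybenzene
Product: 3 2,4-dimethoxybenzene-1,3,5-triol
Conditions: Pd2(dba)3 (cat.), tBuXPhos (cat.), KOH, degassed 1,4-dioxane/H2O, 100 °C, argon; then aq. HCl, 0 °C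
Reagents that add atoms: potassium hydroxide, [K+].[OH-]
Why: Palladium-catalysed hydroxylation of aryl bromides with hydroxide, in which the bulky biaryl phosphine drives C–O reductive elimination; the three bromides are mutually meta, so each phenoxide formed is meta to the remaining C–Br bonds and should not stop further oxidative addition. Exclusion of air and acidic work-up protect the electron-rich triol.

Step 3
Reactants: 3 2,4-dimethoxybenzene-1,3,5-triol
Product: 4 2-iodo-4,6-dimethoxybenzene-1,3,5-triol
Conditions: NIS (1.0 equiv), MeCN, 0 °C, dark, argon; crude product used directly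
Reagents that add atoms: N-iodosuccinimide, O=C1CCC(=O)N1I
Why: Electrophilic aromatic iodination of a phloroglucinol-type ring; the only ring C–H is ortho to two hydroxyls and para to the third, so one equivalent of a mild iodine source should react there without acid and no other site is open.

Step 4
Reactants: 4 2-iodo-4,6-dimethoxybenzene-1,3,5-triol
Product: 5 2-iodo-4,6-dimethoxybenzene-1,3,5-triyl triacetate
Conditions: Ac2O, pyridine, DMAP (cat.), CH2Cl2, 0 °C to rt
Reagents that add atoms: acetic anhydride, CC(=O)OC(C)=O
Why: DMAP-catalysed O-acetylation; it turns the oxidation-prone iodotriol into a storable triacetate and masks the two ortho oxygens until after the palladium steps of the annulation.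

Step 5
Reactants: 6 3,4-bis(benzyloxy)benzaldehyde; 7 dimethyl (1-diazo-2-oxopropyl)phosphonate
Product: 8 4-ethynyl-1,2-bis(benzyloxy)benzene
Conditions: K2CO3, MeOH/THF, 0 °C to rt
Reagents that add atoms: none
Why: Ohira–Bestmann variant of the Seyferth–Gilbert homologation; methanolysis of 7 frees the diazomethylphosphonate anion, which olefinates the non-enolisable aldehyde, and loss of N2 with 1,2-hydrogen shift gives the terminal alkyne. Benzyl ethers are inert to carbonate in methanol.

Step 6
Reactants: 5 2-iodo-4,6-dimethoxybenzene-1,3,5-triyl triacetate; 8 4-ethynyl-1,2-bis(benzyloxy)benzene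
Product: 11 2-[3,4-bis(benzyloxy)phenyl]-5,7-dihydroxy-6,8-dimethoxy-4H-chromen-4-one, via triacetoxy aryl ynone 9 (not isolated), via diethylamino enone 10 (not isolated)
Conditions: PdCl2(PPh3)2 (5 mol %), dppp (5 mol %), CO (1 atm), Et2NH (solvent), 45 °C
Reagents that add atoms: carbon monoxide, [C-]#[O+]
Why: The closest known reaction is the palladium-catalysed carbonylative annulation of ortho-iodophenols or their acetates with terminal aryl alkynes to flavones, a copper-free carbonylative Sonogashira coupling followed by conjugate-addition cyclisation. Zerovalent palladium, formed in the flask from the divalent palladium precatalyst, adds to the C–I bond of 5; CO inserts to give an aroylpalladium species, the amine-deprotonated alkyne 8 takes the place of iodide, and reductive elimination gives ynone 9 with the new C4a–C4 and C4–C3 bonds. Diethylamine then cleaves the three acetates by aminolysis and adds to the ynone to give the (E)-β-aminoenone 10. Ring C closes when an ortho phenoxide oxygen attacks the amine-bearing β-carbon in a 6-endo-trig addition and diethylamine is expelled, which forms O1–C2 and the aromatic pyranone without creating any stereocentre. The step needs carbonylative coupling to beat direct coupling, which copper-free conditions and a CO atmosphere should favour because CO insertion into the crowded aryl–palladium bond is expected to be faster than alkynyl transfer. It also needs flavone to beat aurone; the secondary amine secures this by converting the ynone into an enaminone whose only electrophilic carbon is the future C2. Regiochemistry is not an issue, because the iodide of 5 lies on the mirror plane of the ring and closure through either ortho oxygen gives the same flavone 11.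

Step 7
Reactants: 11 2-[3,4-bis(benzyloxy)phenyl]-5,7-dihydroxy-6,8-dimethoxy-4H-chromen-4-one
Product: 12 5,7-bis(benzyloxy)-2-[3,4-bis(benzyloxy)phenyl]-6,8-dimethoxy-4H-chromen-4-one
Conditions: BnBr (excess), K2CO3, Bu4NI (cat.), DMF, 70 °C
Reagents that add atoms: benzyl bromide, BrCc1ccccc1
Why: Williamson benzylation; the C7 hydroxyl is a vinylogous acid and reacts easily, while the hydrogen-bonded C5 hydroxyl needs a polar aprotic solvent, heat, excess halide and iodide catalysis. Ring A has no C–H, so C-benzylation is excluded.

Step 8
Reactants: 12 5,7-bis(benzyloxy)-2-[3,4-bis(benzyloxy)phenyl]-6,8-dimethoxy-4H-chromen-4-one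
Product: 14 5,7-bis(benzyloxy)-2-[3,4-bis(benzyloxy)phenyl]-3-hydroxy-6,8-dimethoxy-4H-chromen-4-one, via racemic flavone 2,3-epoxide 13 (not isolated)
Conditions: dimethyldioxirane (acetone solution), CH2Cl2, 0 °C to rt; then p-TsOH·H2O (cat.), CH2Cl2, rt
Reagents that add atoms: dimethyldioxirane, CC1(C)OO1
Why: Dioxirane epoxidation of the flavone C2=C3 bond under neutral conditions gives the cis-fused epoxide 13, whose two stereocentres are formed as a racemate and do not persist. Acid opens it at C2 to a cation stabilised by O1 and the aryl ring, and loss of the C3 proton gives the 3-hydroxyflavone, a known flavone-to-flavonol sequence. All phenols are capped and ring A has no C–H to hydroxylate.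

Step 9
Reactants: 14 5,7-bis(benzyloxy)-2-[3,4-bis(benzyloxy)phenyl]-3-hydroxy-6,8-dimethoxy-4H-chromen-4-one
Product: 15 2-(3,4-dihydroxyphenyl)-3,5,7-trihydroxy-6,8-dimethoxy-4H-chromen-4-one (3,5,7,3',4'-pentahydroxy-6,8-dimethoxyflavone)
Conditions: H2 (1 atm), Pd(OH)2/C, THF/MeOH, rt; filtration and concentration under argon
Reagents that add atoms: none
Why: Catalytic hydrogenolysis of four aryl benzyl ethers; the methyl ethers, the carbonyl and the tetrasubstituted C2=C3 bond of the vinylogous ester should be untouched, and the neutral reductive medium releases the air-sensitive polyphenol only at the end.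

## Compound list

1 | 2,4,6-tribromobenzene-1,3-diol (2,4,6-tribromoresorcinol) | Oc1c(Br)cc(Br)c(O)c1Br | starting material
2 | 1,3,5-tribromo-2,4-dimethoxybenzene | COc1c(Br)cc(Br)c(OC)c1Br | intermediate
3 | 2,4-dimethoxybenzene-1,3,5-triol | COc1c(O)cc(O)c(OC)c1O | intermediate
4 | 2-iodo-4,6-dimethoxybenzene-1,3,5-triol | COc1c(O)c(OC)c(O)c(I)c1O | intermediate
5 | 2-iodo-4,6-dimethoxybenzene-1,3,5-triyl triacetate | COc1c(OC(C)=O)c(OC)c(OC(C)=O)c(I)c1OC(C)=O | intermediate
6 | 3,4-bis(benzyloxy)benzaldehyde | O=Cc1ccc(OCc2ccccc2)c(OCc2ccccc2)c1 | starting material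
7 | dimethyl (1-diazo-2-oxopropyl)phosphonate | COP(=O)(OC)C(=[N+]=[N-])C(C)=O | starting material
8 | 4-ethynyl-1,2-bis(benzyloxy)benzene | C#Cc1ccc(OCc2ccccc2)c(OCc2ccccc2)c1 | intermediate
9 | 2-{3-[3,4-bis(benzyloxy)phenyl]prop-2-ynoyl}-4,6-dimethoxybenzene-1,3,5-triyl triacetate | COc1c(OC(C)=O)c(OC)c(OC(C)=O)c(C(=O)C#Cc2ccc(OCc3ccccc3)c(OCc3ccccc3)c2)c1OC(C)=O | intermediate
10 | (E)-3-[3,4-bis(benzyloxy)phenyl]-3-(diethylamino)-1-(2,4,6-trihydroxy-3,5-dimethoxyphenyl)prop-2-en-1-one | CCN(CC)/C(=C/C(=O)c1c(O)c(OC)c(O)c(OC)c1O)c1ccc(OCc2ccccc2)c(OCc2ccccc2)c1 | intermediate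
11 | 2-[3,4-bis(benzyloxy)phenyl]-5,7-dihydroxy-6,8-dimethoxy-4H-chromen-4-one | COc1c(O)c(OC)c2oc(-c3ccc(OCc4ccccc4)c(OCc4ccccc4)c3)cc(=O)c2c1O | intermediate
12 | 5,7-bis(benzyloxy)-2-[3,4-bis(benzyloxy)phenyl]-6,8-dimethoxy-4H-chromen-4-one | COc1c(OCc2ccccc2)c(OC)c2oc(-c3ccc(OCc4ccccc4)c(OCc4ccccc4)c3)cc(=O)c2c1OCc1ccccc1 | intermediate
13 | 5,7-bis(benzyloxy)-2-[3,4-bis(benzyloxy)phenyl]-2,3-epoxy-6,8-dimethoxy-2,3-dihydro-4H-chromen-4-one, the cis-fused 2,3-epoxide of 12, racemic (one enantiomer drawn) | COc1c(OCc2ccccc2)c(OC)c2O[C@@]3(c4ccc(OCc5ccccc5)c(OCc5ccccc5)c4)O[C@H]3C(=O)c2c1OCc1ccccc1 | intermediate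
14 | 5,7-bis(benzyloxy)-2-[3,4-bis(benzyloxy)phenyl]-3-hydroxy-6,8-dimethoxy-4H-chromen-4-one | COc1c(OCc2ccccc2)c(OC)c2oc(-c3ccc(OCc4ccccc4)c(OCc4ccccc4)c3)c(O)c(=O)c2c1OCc1ccccc1 | intermediate
15 | 2-(3,4-dihydroxyphenyl)-3,5,7-trihydroxy-6,8-dimethoxy-4H-chromen-4-one | COc1c(O)c(OC)c2oc(-c3ccc(O)c(O)c3)c(O)c(=O)c2c1O | target

## Step count and risks

Total: 9 steps. Longest linear sequence: 8 steps (steps 1 to 4 and 6 to 9, from 1); the alkyne branch adds step 5.

**Step 6 (key step).**
- What may go wrong: oxidative addition and CO insertion at an iodide with two ortho substituents may be slow. Early aminolysis of the acetates would then expose a free, very electron-rich iodophenol, which invites direct alkyne coupling with five-membered closure to a benzofuran, reductive loss of iodine, or capture of the aroylpalladium species by diethylamine as an amide.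
- Fallback: a palladium-free acylation route that sets out from triol 3 and comes back at flavone 11. Friedel–Crafts acetylation of 3 at its single C–H (Ac2O, BF3·OEt2) would give 1-(2,4,6-trihydroxy-3,5-dimethoxyphenyl)ethan-1-one F1. Its polyanion, made with excess LiN(SiMe3)2 in THF at −78 °C, would be C-acylated by 3,4-bis(benzyloxy)benzoyl chloride F2, prepared from commercial 3,4-bis(benzyloxy)benzoic acid and oxalyl chloride. The resulting 1-[3,4-bis(benzyloxy)phenyl]-3-(2,4,6-trihydroxy-3,5-dimethoxyphenyl)propane-1,3-dione F3 would be cyclodehydrated with catalytic p-TsOH in warm toluene to 11. The ring symmetry again makes the closure unambiguous.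

**Step 2.**
- What may go wrong: the threefold substitution may stop early or suffer hydrodebromination. The phloroglucinol-type phenoxide may be arylated at carbon by an arylpalladium intermediate. The triol may be oxidised by air in hot base.
- Fallback: from tribromide 2, a threefold Ullmann etherification with NaOCH2Ph (from BnOH and NaH; CuI, 3,4,7,8-tetramethyl-1,10-phenanthroline, toluene, 110 °C) would give 1,3,5-tris(benzyloxy)-2,4-dimethoxybenzene F4. Hydrogenolysis (H2, Pd/C, EtOAc) would then release triol 3 under neutral conditions, where the route is rejoined.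

**Step 8.**
- What may go wrong: epoxidation of the crowded, electron-poor enone bond may be slow, so that excess dioxirane starts to oxidise the benzylic C–H bonds of the benzyl ethers, with loss of protecting groups.
- Fallback: from flavone 12, deprotonation at C3 with LiN(iPr)2 in THF at −78 °C and trapping with B(OMe)3 would give dimethyl {5,7-bis(benzyloxy)-2-[3,4-bis(benzyloxy)phenyl]-6,8-dimethoxy-4-oxo-4H-chromen-3-yl}boronate F5. Oxidation with H2O2 and acetic acid would return to flavonol 14.

**Step 7.**
- What may go wrong: alkylation of the hydrogen-bonded C5 hydroxyl, which also has a methoxyl neighbour, may be incomplete, leaving a mixture of mono- and dibenzyl ethers.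
- Fallback: from flavone 11, benzylation at O7 only (1.1 equiv BnBr, K2CO3, acetone) would give 7-(benzyloxy)-2-[3,4-bis(benzyloxy)phenyl]-5-hydroxy-6,8-dimethoxy-4H-chromen-4-one F6, in which the hydrogen bond to the carbonyl serves as the protecting group. Dioxirane epoxidation and acid treatment as in step 8 would give 7-(benzyloxy)-2-[3,4-bis(benzyloxy)phenyl]-3,5-dihydroxy-6,8-dimethoxy-4H-chromen-4-one F7. Hydrogenolysis of its three benzyl ethers would rejoin the route at target 15.

## Further compounds

F1 | step 6 | 1-(2,4,6-trihydroxy-3,5-dimethoxyphenyl)ethan-1-one | COc1c(O)c(OC)c(O)c(C(C)=O)c1O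
F2 | step 6 | 3,4-bis(benzyloxy)benzoyl chloride | O=C(Cl)c1ccc(OCc2ccccc2)c(OCc2ccccc2)c1
F3 | step 6 | 1-[3,4-bis(benzyloxy)phenyl]-3-(2,4,6-trihydroxy-3,5-dimethoxyphenyl)propane-1,3-dione | COc1c(O)c(OC)c(O)c(C(=O)CC(=O)c2ccc(OCc3ccccc3)c(OCc3ccccc3)c2)c1O
F4 | step 2 | 1,3,5-tris(benzyloxy)-2,4-dimethoxybenzene | COc1c(OCc2ccccc2)cc(OCc2ccccc2)c(OC)c1OCc1ccccc1
F5 | step 8 | dimethyl {5,7-bis(benzyloxy)-2-[3,4-bis(benzyloxy)phenyl]-6,8-dimethoxy-4-oxo-4H-chromen-3-yl}boronate | COB(OC)c1c(-c2ccc(OCc3ccccc3)c(OCc3ccccc3)c2)oc2c(OC)c(OCc3ccccc3)c(OC)c(OCc3ccccc3)c2c1=O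
F6 | step 7 | 7-(benzyloxy)-2-[3,4-bis(benzyloxy)phenyl]-5-hydroxy-6,8-dimethoxy-4H-chromen-4-one | COc1c(OCc2ccccc2)c(OC)c2oc(-c3ccc(OCc4ccccc4)c(OCc4ccccc4)c3)cc(=O)c2c1O
F7 | step 7 | 7-(benzyloxy)-2-[3,4-bis(benzyloxy)phenyl]-3,5-dihydroxy-6,8-dimethoxy-4H-chromen-4-one | COc1c(OCc2ccccc2)c(OC)c2oc(-c3ccc(OCc4ccccc4)c(OCc4ccccc4)c3)c(O)c(=O)c2c1O
A1 | alternative 1 | quercetin, 2-(3,4-dihydroxyphenyl)-3,5,7-trihydroxy-4H-chromen-4-one | O=c1c(O)c(-c2ccc(O)c(O)c2)oc2cc(O)cc(O)c12
A2 | alternative 1 | 3,7-bis(benzyloxy)-2-[3,4-bis(benzyloxy)phenyl]-6,8-dibromo-5-hydroxy-4H-chromen-4-one | O=c1c(OCc2ccccc2)c(-c2ccc(OCc3ccccc3)c(OCc3ccccc3)c2)oc2c(Br)c(OCc3ccccc3)c(Br)c(O)c12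
A3 | alternative 1 | 3,7-bis(benzyloxy)-2-[3,4-bis(benzyloxy)phenyl]-5-hydroxy-6,8-dimethoxy-4H-chromen-4-one | O=c1c(OCc2ccccc2)c(-c2ccc(OCc3ccccc3)c(OCc3ccccc3)c2)oc2c(OC)c(OCc3ccccc3)c(OC)c(O)c12
A4 | alternative 2 | methyl (E)-9-[3,4-bis(benzyloxy)phenyl]-2,4-dimethoxy-3,5,7-trioxonon-8-enoate (C2 and C4 epimerisable, mixture) | COC(=O)C(OC)C(=O)C(OC)C(=O)CC(=O)/C=C/c1ccc(OCc2ccccc2)c(OCc2ccccc2)c1
A5 | alternative 2 | (E)-3-[3,4-bis(benzyloxy)phenyl]-1-(2,4,6-trihydroxy-3,5-dimethoxyphenyl)prop-2-en-1-one | COc1c(O)c(OC)c(O)c(C(=O)/C=C/c2ccc(OCc3ccccc3)c(OCc3ccccc3)c2)c1O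
A6 | alternative 3 | 1-[4-(benzyloxy)-2,6-dibromo-3,5-dimethoxyphenyl]-2-(benzyloxy)-3-[3,4-bis(benzyloxy)phenyl]propane-1,3-dione (racemic, enolisable) | COc1c(OCc2ccccc2)c(OC)c(Br)c(C(=O)C(OCc2ccccc2)C(=O)c2ccc(OCc3ccccc3)c(OCc3ccccc3)c2)c1Br
A7 | alternative 3 | 3,7-bis(benzyloxy)-2-[3,4-bis(benzyloxy)phenyl]-5-bromo-6,8-dimethoxy-4H-chromen-4-one | COc1c(OCc2ccccc2)c(OC)c2oc(-c3ccc(OCc4ccccc4)c(OCc4ccccc4)c3)c(OCc3ccccc3)c(=O)c2c1Br
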